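**Plan**
- Retrosynthesis: the diaryl ether bonds B–O–C (at the ring C carbon), C–O–D (at the ring D carbon) and D–O–E (at the ring E carbon) are cut as copper-mediated O-arylations. The A–O–B ether is not cut; ring A itself is opened at C2–C3 and C5–C6 into an aryloxymalonate and diethyl acetonedicarboxylate.
- Enabling feature: with ring A numbered C1(OH), C2(H), C3(OH), C4(OAr), C5(OH), C6(H), the ether carbon C4 sits between the hydroxylated carbons C3 and C5. C3–C4–C5 is therefore an O-substituted malonyl unit and C2–C1–C6 an acetone unit.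
- Forward, AB half: syringaldehyde gives the ring B phenol, which is O-alkylated with bromomalonate; ring A is built on that oxygen (step 4), then decarboxylated, methylated and debenzylated to the AB phenol.
- Forward, CDE half: rings D and E are joined by Chan–Lam coupling, the bromide is turned into a boronic acid and coupled to 5-iodovanillin (ring C). The CDE iodide and the AB phenol are joined by Ullmann coupling.
- Finish: Baeyer–Villiger oxidation converts the ring C aldehyde into the last phenol, and BBr3 removes the eleven methyl groups.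
- Stereochemistry: the target is achiral, with no stereocentre and no double-bond isomerism; regiochemistry comes from the substitution patterns of the building blocks.

Key step: step 4

Assumption: in the two Chan–Lam couplings (steps 8 and 10) oxygen from air is the terminal oxidant, so the copper ends as divalent copper and is not consumed in the balanced equation.
Remark: compound 8 and the fallback compounds F1 and F2 carry enolizable sp3 centres and are racemic or diastereomeric mixtures; none of this reaches the target.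

**Route**

Step 1
Reactants: 1 syringaldehyde (4-hydroxy-3,5-dimethoxybenzaldehyde)
Product: 2 4-(benzyloxy)-3,5-dimethoxybenzaldehyde
Conditions: BnBr, K2CO3, DMF, rt
Reagents that add atoms: benzyl bromide, BrCc1ccccc1
Why: Williamson ether synthesis on a phenoxide made acidic by the para-formyl group; benzyl is chosen because it should survive alkoxide at 140 °C and later leave by hydrogenolysis without touching methyl or diaryl ethers.

Step 2
Reactants: 2 4-(benzyloxy)-3,5-dimethoxybenzaldehyde
Product: 4 4-(benzyloxy)-3,5-dimethoxyphenol, via aryl formate 3 (not isolated)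
Conditions: mCPBA, CH2Cl2, 0 °C to rt; then K2CO3 (cat.), MeOH, rt
Reagents that add atoms: 3-chloroperbenzoic acid (mCPBA), OOC(=O)c1cccc(Cl)c1
Why: Baeyer–Villiger oxidation of an electron-rich O-alkylated benzaldehyde, in which the aryl group migrates in the Criegee intermediate to give the formate that methanolysis cleaves to the phenol.

Step 3
Reactants: 4 4-(benzyloxy)-3,5-dimethoxyphenol; 5 diethyl bromomalonate
Product: 6 diethyl 2-[4-(benzyloxy)-3,5-dimethoxyphenoxy]propanedioate
Conditions: K2CO3, acetone, reflux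
Reagents that add atoms: none
Why: SN2 O-alkylation of a phenoxide by the doubly activated secondary bromide (Williamson type, as in aryloxymalonate and benzofuran syntheses), which places the ring B oxygen on the carbon that becomes C4 of ring A.

Step 4
Reactants: 6 diethyl 2-[4-(benzyloxy)-3,5-dimethoxyphenoxy]propanedioate; 7 diethyl acetonedicarboxylate (diethyl 3-oxopentanedioate)
Product: 9 diethyl 5-[4-(benzyloxy)-3,5-dimethoxyphenoxy]-2,4,6-trihydroxybenzene-1,3-dicarboxylate, via acyclic Claisen adduct 8 (not isolated)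
Conditions: NaOEt (2.2 equiv), xylene, 135–140 °C, slow addition of 7 with distillation of EtOH; then 2 M HCl, 0 °C
Reagents that add atoms: none
Why: One enolate carbon of 7 attacks an ester carbonyl of 6 and expels ethoxide (intermolecular Claisen condensation) to give 8, whose remaining CH2 then attacks the second malonate ester (Dieckmann condensation), so that C2–C3 and C5–C6 of ring A are formed and the cyclohexane-1,3,5-trione tautomerizes to the aromatic triol. The closest known reaction is the sodium ethoxide condensation of diethyl malonate with diethyl acetonedicarboxylate to diethyl phloroglucinoldicarboxylate. Ring A closes by a 6-exo-trig attack of the ester enolate carbon on the ester carbonyl (enolexo, allowed by Baldwin's rules). No stereocentre is created, because the sp3 centres of 8 and of the trione disappear on enolization. The step needs C- over O-acylation and cross- over self-condensation of 7; reversible sodium enolate conditions, a low standing concentration of 7, removal of EtOH and the irreversible aromatization to a polyanion should secure this, and there is no regiochemical question because both partners are symmetric. The aryl–O–C4 bond is already in place from step 3, so the ether carbon flanked by two oxygens never has to undergo an aryl coupling.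

Step 5
Reactants: 9 diethyl 5-[4-(benzyloxy)-3,5-dimethoxyphenoxy]-2,4,6-trihydroxybenzene-1,3-dicarboxylate
Product: 11 2-[4-(benzyloxy)-3,5-dimethoxyphenoxy]benzene-1,3,5-triol, via diacid 10 (not isolated)
Conditions: 2 M NaOH (degassed), reflux, Ar; then HCl to pH 1, 80 °C
Reagents that add atoms: none
Why: Ester saponification followed by decarboxylation of a 2,4,6-trihydroxybenzoic acid, which loses CO2 readily through its keto tautomer (a vinylogous β-keto acid), while benzyl and aryl ethers are inert.

Step 6
Reactants: 11 2-[4-(benzyloxy)-3,5-dimethoxyphenoxy]benzene-1,3,5-triol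
Product: 12 2-[4-(benzyloxy)-3,5-dimethoxyphenoxy]-1,3,5-trimethoxybenzene
Conditions: Me2SO4, K2CO3, acetone, reflux
Reagents that add atoms: dimethyl sulfate, COS(=O)(=O)OC
Why: Williamson O-methylation under the standard conditions for phloroglucinols, where the hard electrophile and weak base should keep C-methylation low.

Step 7
Reactants: 12 2-[4-(benzyloxy)-3,5-dimethoxyphenoxy]-1,3,5-trimethoxybenzene
Product: 13 2,6-dimethoxy-4-(2,4,6-trimethoxyphenoxy)phenol (AB phenol)
Conditions: H2 (1 atm), 10% Pd/C, EtOAc/MeOH, rt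
Reagents that add atoms: none
Why: Hydrogenolysis of the benzyl ether over palladium on carbon should free only the ring B phenol, since methyl and diaryl ethers are not cleaved.

Step 8
Reactants: 14 4-bromo-2,6-dimethoxyphenol; 15 (3,4,5-trimethoxyphenyl)boronic acid
Product: 16 5-bromo-1,3-dimethoxy-2-(3,4,5-trimethoxyphenoxy)benzene (DE bromide)
Conditions: Cu(OAc)2 (1 equiv), pyridine, 4 Å MS, CH2Cl2, dry air, rt
Reagents that add atoms: none
Why: Chan–Lam–Evans oxidative O-arylation at room temperature, which tolerates doubly ortho-substituted phenols and electron-rich boronic acids and leaves the aryl bromide untouched.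

Step 9
Reactants: 16 5-bromo-1,3-dimethoxy-2-(3,4,5-trimethoxyphenoxy)benzene
Product: 19 [3,5-dimethoxy-4-(3,4,5-trimethoxyphenoxy)phenyl]boronic acid, via aryllithium 17 (not isolated), via lithium triisopropoxyborate 18 (not isolated)
Conditions: n-BuLi, THF, −78 °C; B(OiPr)3, −78 °C to rt; 1 M HCl
Reagents that add atoms: triisopropyl borate, CC(C)OB(OC(C)C)OC(C)C; water, O
Why: Bromine–lithium exchange at −78 °C is faster than ortho-lithiation of the methoxyarenes, and borate trapping followed by acidic hydrolysis is the standard arylboronic acid synthesis.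

Step 10
Reactants: 19 [3,5-dimethoxy-4-(3,4,5-trimethoxyphenoxy)phenyl]boronic acid; 20 5-iodovanillin (4-hydroxy-3-iodo-5-methoxybenzaldehyde)
Product: 21 4-[3,5-dimethoxy-4-(3,4,5-trimethoxyphenoxy)phenoxy]-3-iodo-5-methoxybenzaldehyde (CDE iodide)
Conditions: Cu(OAc)2 (1 equiv), pyridine, Et3N, 4 Å MS, CH2Cl2, dry air, rt
Reagents that add atoms: none
Why: Chan–Lam–Evans O-arylation of an acidic phenol flanked by iodine and methoxy, the situation known from couplings of 2,6-diiodophenols with para-oxygenated arylboronic acids, with aryl iodide and aldehyde inert to divalent copper at room temperature.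

Step 11
Reactants: 13 2,6-dimethoxy-4-(2,4,6-trimethoxyphenoxy)phenol; 21 4-[3,5-dimethoxy-4-(3,4,5-trimethoxyphenoxy)phenoxy]-3-iodo-5-methoxybenzaldehyde
Product: 22 3-[2,6-dimethoxy-4-(2,4,6-trimethoxyphenoxy)phenoxy]-4-[3,5-dimethoxy-4-(3,4,5-trimethoxyphenoxy)phenoxy]-5-methoxybenzaldehyde (ABCDE aldehyde)
Conditions: CuI (20 mol %), picolinic acid (40 mol %), K3PO4, DMSO, 90 °C, Ar
Reagents that add atoms: none
Why: Ligand-accelerated Ullmann diaryl ether synthesis under conditions developed for ortho-substituted phenols and aryl iodides; the phenoxide of 13 is electron-rich, the C–I bond of 21 is activated by the meta-formyl group, and the aldehyde has no α-hydrogen.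

Step 12
Reactants: 22 ABCDE aldehyde
Product: 24 3-[2,6-dimethoxy-4-(2,4,6-trimethoxyphenoxy)phenoxy]-4-[3,5-dimethoxy-4-(3,4,5-trimethoxyphenoxy)phenoxy]-5-methoxyphenol, via aryl formate 23 (not isolated)
Conditions: mCPBA (1.2 equiv), CH2Cl2, 0 °C; then K2CO3 (cat.), MeOH, rt
Reagents that add atoms: 3-chloroperbenzoic acid (mCPBA), OOC(=O)c1cccc(Cl)c1
Why: Baeyer–Villiger oxidation of the only carbonyl group, with migration of the aryl group that carries a para-aryloxy donor, followed by methanolysis of the formate; low temperature and a small excess of peracid should spare the electron-rich rings.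

Step 13
Reactants: 24 ABCDE phenol
Product: 25 2-[3,5-dihydroxy-4-[2-[3,5-dihydroxy-4-(3,4,5-trihydroxyphenoxy)phenoxy]-3,5-dihydroxyphenoxy]phenoxy]benzene-1,3,5-triol (CNP0227069.0)
Conditions: BBr3 (excess), CH2Cl2, −78 °C to rt, Ar; then H2O, 0 °C
Reagents that add atoms: none
Why: Lewis-acid ether cleavage in which BBr3 coordinates each methoxy oxygen and bromide removes the methyl group by SN2, while the four diaryl ether bonds offer no sp3 carbon and should stay intact; hydrolysis of the aryl borates frees the twelve phenols.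

**Compound list**
1 | syringaldehyde | COc1cc(C=O)cc(OC)c1O | starting material
2 | 4-(benzyloxy)-3,5-dimethoxybenzaldehyde | COc1cc(C=O)cc(OC)c1OCc1ccccc1 | intermediate
3 | 4-(benzyloxy)-3,5-dimethoxyphenyl formate | COc1cc(OC=O)cc(OC)c1OCc1ccccc1 | intermediate
4 | 4-(benzyloxy)-3,5-dimethoxyphenol | COc1cc(O)cc(OC)c1OCc1ccccc1 | intermediate
5 | diethyl bromomalonate | CCOC(=O)C(Br)C(=O)OCC | starting material
6 | diethyl 2-[4-(benzyloxy)-3,5-dimethoxyphenoxy]propanedioate | CCOC(=O)C(Oc1cc(OC)c(OCc2ccccc2)c(OC)c1)C(=O)OCC | intermediate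
7 | diethyl acetonedicarboxylate | CCOC(=O)CC(=O)CC(=O)OCC | starting material
8 | diethyl 2-{2-[4-(benzyloxy)-3,5-dimethoxyphenoxy]-3-ethoxy-3-oxopropanoyl}-3-oxopentanedioate (mixture of stereoisomers and enol forms) | CCOC(=O)CC(=O)C(C(=O)OCC)C(=O)C(Oc1cc(OC)c(OCc2ccccc2)c(OC)c1)C(=O)OCC | intermediate
9 | diethyl 5-[4-(benzyloxy)-3,5-dimethoxyphenoxy]-2,4,6-trihydroxybenzene-1,3-dicarboxylate | CCOC(=O)c1c(O)c(C(=O)OCC)c(O)c(Oc2cc(OC)c(OCc3ccccc3)c(OC)c2)c1O | intermediate
10 | 5-[4-(benzyloxy)-3,5-dimethoxyphenoxy]-2,4,6-trihydroxybenzene-1,3-dicarboxylic acid | OC(=O)c1c(O)c(C(O)=O)c(O)c(Oc2cc(OC)c(OCc3ccccc3)c(OC)c2)c1O | intermediate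
11 | 2-[4-(benzyloxy)-3,5-dimethoxyphenoxy]benzene-1,3,5-triol | Oc1cc(O)c(Oc2cc(OC)c(OCc3ccccc3)c(OC)c2)c(O)c1 | intermediate
12 | 2-[4-(benzyloxy)-3,5-dimethoxyphenoxy]-1,3,5-trimethoxybenzene | COc1cc(OC)c(Oc2cc(OC)c(OCc3ccccc3)c(OC)c2)c(OC)c1 | intermediate
13 | 2,6-dimethoxy-4-(2,4,6-trimethoxyphenoxy)phenol | COc1cc(OC)c(Oc2cc(OC)c(O)c(OC)c2)c(OC)c1 | intermediate
14 | 4-bromo-2,6-dimethoxyphenol | COc1cc(Br)cc(OC)c1O | starting material
15 | (3,4,5-trimethoxyphenyl)boronic acid | COc1cc(B(O)O)cc(OC)c1OC | starting material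
16 | 5-bromo-1,3-dimethoxy-2-(3,4,5-trimethoxyphenoxy)benzene | COc1cc(Br)cc(OC)c1Oc1cc(OC)c(OC)c(OC)c1 | intermediate
17 | [3,5-dimethoxy-4-(3,4,5-trimethoxyphenoxy)phenyl]lithium | [Li]c1cc(OC)c(Oc2cc(OC)c(OC)c(OC)c2)c(OC)c1 | intermediate
18 | lithium [3,5-dimethoxy-4-(3,4,5-trimethoxyphenoxy)phenyl]tri(propan-2-yloxy)borate | [Li+].CC(C)O[B-](OC(C)C)(OC(C)C)c1cc(OC)c(Oc2cc(OC)c(OC)c(OC)c2)c(OC)c1 | intermediate
19 | [3,5-dimethoxy-4-(3,4,5-trimethoxyphenoxy)phenyl]boronic acid | COc1cc(B(O)O)cc(OC)c1Oc1cc(OC)c(OC)c(OC)c1 | intermediate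
20 | 5-iodovanillin (4-hydroxy-3-iodo-5-methoxybenzaldehyde) | COc1cc(C=O)cc(I)c1O | starting material
21 | 4-[3,5-dimethoxy-4-(3,4,5-trimethoxyphenoxy)phenoxy]-3-iodo-5-methoxybenzaldehyde | COc1cc(C=O)cc(I)c1Oc1cc(OC)c(Oc2cc(OC)c(OC)c(OC)c2)c(OC)c1 | intermediate
22 | 3-[2,6-dimethoxy-4-(2,4,6-trimethoxyphenoxy)phenoxy]-4-[3,5-dimethoxy-4-(3,4,5-trimethoxyphenoxy)phenoxy]-5-methoxybenzaldehyde | COc1cc(C=O)cc(Oc2c(OC)cc(Oc3c(OC)cc(OC)cc3OC)cc2OC)c1Oc1cc(OC)c(Oc2cc(OC)c(OC)c(OC)c2)c(OC)c1 | intermediate
23 | 3-[2,6-dimethoxy-4-(2,4,6-trimethoxyphenoxy)phenoxy]-4-[3,5-dimethoxy-4-(3,4,5-trimethoxyphenoxy)phenoxy]-5-methoxyphenyl formate | COc1cc(OC=O)cc(Oc2c(OC)cc(Oc3c(OC)cc(OC)cc3OC)cc2OC)c1Oc1cc(OC)c(Oc2cc(OC)c(OC)c(OC)c2)c(OC)c1 | intermediate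
24 | 3-[2,6-dimethoxy-4-(2,4,6-trimethoxyphenoxy)phenoxy]-4-[3,5-dimethoxy-4-(3,4,5-trimethoxyphenoxy)phenoxy]-5-methoxyphenol | COc1cc(O)cc(Oc2c(OC)cc(Oc3c(OC)cc(OC)cc3OC)cc2OC)c1Oc1cc(OC)c(Oc2cc(OC)c(OC)c(OC)c2)c(OC)c1 | intermediate
25 | 2-[3,5-dihydroxy-4-[2-[3,5-dihydroxy-4-(3,4,5-trihydroxyphenoxy)phenoxy]-3,5-dihydroxyphenoxy]phenoxy]benzene-1,3,5-triol (achiral) | Oc1cc(O)c(Oc2cc(O)c(Oc3cc(O)cc(O)c3Oc3cc(O)c(Oc4cc(O)c(O)c(O)c4)c(O)c3)c(O)c2)c(O)c1 | target

**Step count**
Total: 13 steps. Longest linear sequence: 10 steps (steps 1–7, then 11–13); the CDE branch (steps 8–10) is 3 steps.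

**Steps most likely to fail**

Step 4. The enolate of 7 may condense with itself (aldol/Claisen path to an orcinol-type arene) or close through oxygen to a pyranone faster than it C-acylates 6, whose ester carbonyls are masked for much of the time as the malonate's own enolate. The fallback keeps the same two ring bonds but forms them one at a time with an activated acyl donor. It sets out from 6: one equivalent of KOH in EtOH, then acidification, should give the half ester 2-[4-(benzyloxy)-3,5-dimethoxyphenoxy]-3-ethoxy-3-oxopropanoic acid F1. (COCl)2 with catalytic DMF in CH2Cl2 should convert this into the acid chloride ethyl 2-[4-(benzyloxy)-3,5-dimethoxyphenoxy]-3-chloro-3-oxopropanoate F2. C-acylation of the magnesium enolate of 7 with F2 (MgCl2, Et3N, MeCN, 0 °C) should deliver 8 as an isolated compound, and NaOEt in EtOH at reflux should then close and aromatize it, returning to the route at 9.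

Step 11. Carbon–oxygen bond formation at copper between two ortho-substituted partners may be slow, so that protodeiodination of the iodide and oxidative degradation of the electron-rich phenol take over. The fallback changes the order of assembly so that the hindered phenol meets a small iodide that can be used in excess. It sets out from 13: 5-iodovanillin 20 is benzylated (BnBr, K2CO3, DMF) to 4-(benzyloxy)-3-iodo-5-methoxybenzaldehyde F3. Ullmann coupling of 13 with an excess of F3 (CuI, picolinic acid, K3PO4, DMSO, 90 °C) should give 4-(benzyloxy)-3-[2,6-dimethoxy-4-(2,4,6-trimethoxyphenoxy)phenoxy]-5-methoxybenzaldehyde F4. Debenzylation with BCl3 and pentamethylbenzene at −78 °C, which spares aldehyde and methyl ethers, should give 3-[2,6-dimethoxy-4-(2,4,6-trimethoxyphenoxy)phenoxy]-4-hydroxy-5-methoxybenzaldehyde F5. Chan–Lam coupling of F5 with boronic acid 19 (Cu(OAc)2, pyridine, 4 Å MS, air) returns to the route at 22.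

Step 10. Coupling at copper may be sluggish for an acidic, doubly ortho-substituted phenol, while the boronic acid is consumed by protodeboronation, homocoupling and oxidation to its phenol. The fallback replaces copper catalysis by a metal-free aryl transfer from trivalent iodine. It sets out from 19: treatment with 1-(diacetoxyiodo)-4-methoxybenzene and BF3·OEt2 in CH2Cl2 should give [3,5-dimethoxy-4-(3,4,5-trimethoxyphenoxy)phenyl](4-methoxyphenyl)iodonium tetrafluoroborate F6. Reaction of F6 with the potassium phenoxide of 20 (t-BuOK, THF, rt) should transfer the ring D aryl group, since the more electron-rich anisyl group stays on iodine and hindered phenoxides are good partners in such arylations. This returns to the route at 21.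

Further compounds
F1 | step 4 | 2-[4-(benzyloxy)-3,5-dimethoxyphenoxy]-3-ethoxy-3-oxopropanoic acid (racemic) | CCOC(=O)C(Oc1cc(OC)c(OCc2ccccc2)c(OC)c1)C(O)=O
F2 | step 4 | ethyl 2-[4-(benzyloxy)-3,5-dimethoxyphenoxy]-3-chloro-3-oxopropanoate (racemic) | CCOC(=O)C(Oc1cc(OC)c(OCc2ccccc2)c(OC)c1)C(Cl)=O
F3 | step 11 | 4-(benzyloxy)-3-iodo-5-methoxybenzaldehyde | COc1cc(C=O)cc(I)c1OCc1ccccc1
F4 | step 11 | 4-(benzyloxy)-3-[2,6-dimethoxy-4-(2,4,6-trimethoxyphenoxy)phenoxy]-5-methoxybenzaldehyde | COc1cc(C=O)cc(Oc2c(OC)cc(Oc3c(OC)cc(OC)cc3OC)cc2OC)c1OCc1ccccc1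
F5 | step 11 | 3-[2,6-dimethoxy-4-(2,4,6-trimethoxyphenoxy)phenoxy]-4-hydroxy-5-methoxybenzaldehyde | COc1cc(C=O)cc(Oc2c(OC)cc(Oc3c(OC)cc(OC)cc3OC)cc2OC)c1O
F6 | step 10 | [3,5-dimethoxy-4-(3,4,5-trimethoxyphenoxy)phenyl](4-methoxyphenyl)iodonium tetrafluoroborate | COc1ccc([I+]c2cc(OC)c(Oc3cc(OC)c(OC)c(OC)c3)c(OC)c2)cc1.F[B-](F)(F)F
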